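The lactone C=O that activates the key step stands at the ring carbon that ends as the oxolane CH2; it is removed afterwards in two reductions.
Retrosynthesis: the two phenolic benzyl ethers and the silyl ether on CH2OH come off last, and the ring CH2 (C-2) is traced back to a lactone C=O, so that the carbinol carbon C-3 becomes the α-carbon of a γ-butyrolactone.
The C-3–OH bond and the bond between the benzylic CH2 and its guaiacyl ring are then cut together, giving an aryl Grignard reagent, an α-methylene lactone and an electrophilic oxygen source. The feature that allows this is the exocyclic C=CH2 on C-3 conjugated to the C-2 carbonyl of the five-membered ring, whose enolate carbon lies next to C-4 with its bulky CH2OSi group.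
The methylene carbon is removed next (lactone α-methylenation), and the C-4–C-5 and lactone C–O bonds are cut to an Evans syn-aldol/lactonisation of a succinate imide with O-benzylvanillin.
Forward, the only ring is closed once, as the lactone in step 2, and kept to the end: the imide is trimmed to CH2OSi, the lactone is methylenated, arylated and hydroxylated in one flask, and its C=O is reduced to CH2.
Stereochemistry: C-5 and C-4 are set by the bought (R)-4-benzyl-oxazolidinone auxiliary, and C-3 is relayed from C-4 by substrate control in the key step; no stereocentre is touched afterwards.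

Key step: step 7

Remark: ring atoms are numbered as in the target oxolan-3-ol (O-1, C-2 ring CH2, C-3 carbinol carbon, C-4 CH bearing CH2OH, C-5 CH bearing aryl). The oxolan-2-one intermediates keep these numbers, with C-2 as the carbonyl carbon.

Step 1
Reactants: 1 (R)-4-benzyl-1,3-oxazolidin-2-one; 2 methyl 4-chloro-4-oxobutanoate
Product: 3 methyl 4-[(4R)-4-benzyl-2-oxo-1,3-oxazolidin-3-yl]-4-oxobutanoate
Conditions: n-BuLi, THF, −78 °C; then 2, −78 → 0 °C
Reagents that add atoms: none
Why: N-acylation of the lithiated oxazolidinone by the acid chloride (imide formation) is fast at low temperature and should leave the methyl ester untouched; no stereocentre is formed.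

Step 2
Reactants: 3 methyl 4-[(4R)-4-benzyl-2-oxo-1,3-oxazolidin-3-yl]-4-oxobutanoate; 4 4-(benzyloxy)-3-methoxybenzaldehyde
Product: 6 (4R)-4-benzyl-3-{[(2R,3R)-2-[4-(benzyloxy)-3-methoxyphenyl]-5-oxooxolan-3-yl]carbonyl}-1,3-oxazolidin-2-one (trans lactone imide), via syn-aldol adduct 5 (not isolated)
Conditions: Bu2BOTf, i-Pr2NEt, CH2Cl2, 0 °C; then 4, −78 → 0 °C; H2O2, pH 7 phosphate buffer, MeOH, 0 °C; then PPTS (cat.), PhMe, 50 °C
Reagents that add atoms: none
Why: Evans syn-aldol reaction: the Z-boron enolate of the imide (the ester is not enolised) should add to the aldehyde through a chair Zimmerman–Traxler transition state, with the benzyl group of the (R)-auxiliary shielding one enolate face, which sets both new centres (3R,4R in 5), and the benzylic hydroxyl then closes on the methyl ester (lactonisation, 5-exo-trig) to the 4,5-trans lactone.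

Step 3
Reactants: 6 trans lactone imide
Product: 7 (2R,3R)-2-[4-(benzyloxy)-3-methoxyphenyl]-5-oxooxolane-3-carboxylic acid
Conditions: LiOH, H2O2, THF/H2O, 0 °C; Na2SO3 (aq); HCl to pH 2
Reagents that add atoms: hydrogen peroxide, OO (as LiOOH; supplies the OH oxygen of the acid)
Why: Hydroperoxide-mediated imide cleavage attacks the exocyclic imide carbonyl selectively and returns the auxiliary; any lactone opened by hydroxide should reclose on acidification, and no stereocentre is touched.

Step 4
Reactants: 7 (2R,3R)-2-[4-(benzyloxy)-3-methoxyphenyl]-5-oxooxolane-3-carboxylic acid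
Product: 8 (4S,5R)-5-[4-(benzyloxy)-3-methoxyphenyl]-4-(hydroxymethyl)oxolan-2-one
Conditions: BH3·SMe2, THF, 0 °C → rt; MeOH
Reagents that add atoms: none
Why: Chemoselective borane reduction of a carboxylic acid (via the acyloxyborane) in the presence of a lactone; the descriptor at C-4 changes only through the priority rules.

Step 5
Reactants: 8 (4S,5R)-5-[4-(benzyloxy)-3-methoxyphenyl]-4-(hydroxymethyl)oxolan-2-one
Product: 9 (4S,5R)-5-[4-(benzyloxy)-3-methoxyphenyl]-4-{[(tert-butyldiphenylsilyl)oxy]methyl}oxolan-2-one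
Conditions: TBDPSCl, imidazole, DMF, 0 °C → rt
Reagents that add atoms: tert-butyl(chloro)diphenylsilane, CC(C)(C)[Si](Cl)(c1ccccc1)c1ccccc1
Why: Silyl ether formation at the primary alcohol blocks translactonisation and places a bulky group on C-4 that shields one face of the later enolate.

Step 6
Reactants: 9 silyl-protected lactone
Product: 12 (4S,5R)-5-[4-(benzyloxy)-3-methoxyphenyl]-4-{[(tert-butyldiphenylsilyl)oxy]methyl}-3-methylideneoxolan-2-one, via Mannich base 10 (not isolated), via trimethylammonium iodide 11 (not isolated)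
Conditions: LiN(SiMe3)2, THF, −78 °C; CH2=NMe2+ I−, −78 °C → rt; MeI, MeOH, rt; DBU, CH2Cl2, rt
Reagents that add atoms: Eschenmoser's salt, C=[N+](C)C.[I-]
Why: Lactone α-methylenation by Mannich reaction of the lithium enolate with Eschenmoser's salt, quaternisation and E1cB elimination; the transient α-centre is erased on elimination, and C-4 and C-5 are not enolisable under these conditions.

Step 7
Reactants: 12 α-methylene lactone; 13 1-(benzyloxy)-4-bromo-2-methoxybenzene
Product: 16 (3R,4S,5R)-3-{[4-(benzyloxy)-3-methoxyphenyl]methyl}-5-[4-(benzyloxy)-3-methoxyphenyl]-4-{[(tert-butyldiphenylsilyl)oxy]methyl}-3-hydroxyoxolan-2-one, via aryl Grignard reagent 14 (not isolated), via bromomagnesium lactone enolate 15 (not isolated)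
Conditions: 13, Mg, THF, 50 °C; CuBr·SMe2 (10 mol %), THF, −40 °C, then 12 (slow addition); then 2-(phenylsulfonyl)-3-phenyloxaziridine, −78 → −20 °C; NH4Cl (aq)
Reagents that add atoms: 2-(phenylsulfonyl)-3-phenyloxaziridine, O=S(=O)(N1OC1c1ccccc1)c1ccccc1
Why: Copper-catalysed 1,4-addition of Grignard reagent 14 to the exocyclic C=CH2 of 12 forms the aryl–CH2 bond and gives the tetrasubstituted magnesium enolate 15, which is oxidised in the same flask by the N-sulfonyloxaziridine (electrophilic α-hydroxylation). The closest known reaction types are aryl cuprate addition to α-methylene-γ-butyrolactones and oxaziridine hydroxylation of α-benzyl-γ-butyrolactone enolates, run here in tandem as a three-component coupling. No ring is closed. The new stereocentre C-3 is controlled by the neighbouring C-4 centre: the oxaziridine should approach the planar enolate anti to the CH2OTBDPS group, so that OH ends up trans and the new benzyl group cis to it. The step needs 1,4- over 1,2-selectivity, which the soft organocopper species and the unhindered exocyclic methylene should secure, and face selectivity, which the bulky silyloxymethyl group next to the enolate carbon should secure against the more distant C-5 aryl group.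

Step 8
Reactants: 16 α-hydroxy lactone
Product: 17 (3R,4S,5R)-3-{[4-(benzyloxy)-3-methoxyphenyl]methyl}-5-[4-(benzyloxy)-3-methoxyphenyl]-4-{[(tert-butyldiphenylsilyl)oxy]methyl}oxolane-2,3-diol (lactol; mixture of C-2 anomers)
Conditions: i-Bu2AlH, CH2Cl2, −78 °C; KNaC4H4O6 (aq)
Reagents that add atoms: none
Why: Partial reduction of a lactone to the lactol with i-Bu2AlH; the tetrahedral aluminium alkoxide, chelated by the neighbouring alkoxide, should persist until work-up, and the anomeric mixture is of no consequence.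

Step 9
Reactants: 17 lactol
Product: 18 (3R,4S,5R)-3-{[4-(benzyloxy)-3-methoxyphenyl]methyl}-5-[4-(benzyloxy)-3-methoxyphenyl]-4-{[(tert-butyldiphenylsilyl)oxy]methyl}oxolan-3-ol
Conditions: Et3SiH, BF3·OEt2, CH2Cl2, −78 → −40 °C; NaHCO3 (aq)
Reagents that add atoms: none
Why: Ionic hydrogenation: BF3·OEt2 converts the lactol into the ring oxocarbenium ion, which the silane reduces at C-2 only, so the anomeric centre is erased and C-3, C-4 and C-5 stay as set.

Step 10
Reactants: 18 silyl-protected oxolane
Product: 19 (3R,4S,5R)-3-{[4-(benzyloxy)-3-methoxyphenyl]methyl}-5-[4-(benzyloxy)-3-methoxyphenyl]-4-(hydroxymethyl)oxolan-3-ol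
Conditions: n-Bu4NF, AcOH, THF, rt
Reagents that add atoms: none
Why: Fluoride-mediated desilylation of the primary silyl ether; the buffered conditions leave the benzyl ethers and the benzylic ring ether alone.

Step 11
Reactants: 19 bis(benzyl ether) diol
Product: 20 (3R,4S,5R)-5-(4-hydroxy-3-methoxyphenyl)-3-[(4-hydroxy-3-methoxyphenyl)methyl]-4-(hydroxymethyl)oxolan-3-ol (target, CID44566587)
Conditions: H2 (1 atm), Pd/C, EtOAc, rt, short reaction time
Reagents that add atoms: none
Why: Hydrogenolysis of the two aryl benzyl ethers, which under neutral conditions should be cleaved much faster than the more hindered secondary benzylic C-5–O bond of the ring.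

Compound list
1 | (R)-4-benzyl-1,3-oxazolidin-2-one | O=C1N[C@H](Cc2ccccc2)CO1 | starting material
2 | methyl 4-chloro-4-oxobutanoate | COC(=O)CCC(Cl)=O | starting material
3 | methyl 4-[(4R)-4-benzyl-2-oxo-1,3-oxazolidin-3-yl]-4-oxobutanoate | COC(=O)CCC(=O)N1C(=O)OC[C@H]1Cc1ccccc1 | intermediate
4 | 4-(benzyloxy)-3-methoxybenzaldehyde | COc1cc(C=O)ccc1OCc1ccccc1 | starting material
5 | methyl (3R,4R)-3-{[(4R)-4-benzyl-2-oxo-1,3-oxazolidin-3-yl]carbonyl}-4-[4-(benzyloxy)-3-methoxyphenyl]-4-hydroxybutanoate (syn-aldol adduct, not isolated) | COC(=O)C[C@H]([C@@H](O)c1ccc(OCc2ccccc2)c(OC)c1)C(=O)N1C(=O)OC[C@H]1Cc1ccccc1 | intermediate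
6 | (4R)-4-benzyl-3-{[(2R,3R)-2-[4-(benzyloxy)-3-methoxyphenyl]-5-oxooxolan-3-yl]carbonyl}-1,3-oxazolidin-2-one | O=C1O[C@@H](c2ccc(OCc3ccccc3)c(OC)c2)[C@@H](C1)C(=O)N1C(=O)OC[C@H]1Cc1ccccc1 | intermediate
7 | (2R,3R)-2-[4-(benzyloxy)-3-methoxyphenyl]-5-oxooxolane-3-carboxylic acid | O=C1O[C@@H](c2ccc(OCc3ccccc3)c(OC)c2)[C@@H](C1)C(=O)O | intermediate
8 | (4S,5R)-5-[4-(benzyloxy)-3-methoxyphenyl]-4-(hydroxymethyl)oxolan-2-one | O=C1O[C@@H](c2ccc(OCc3ccccc3)c(OC)c2)[C@@H](C1)CO | intermediate
9 | (4S,5R)-5-[4-(benzyloxy)-3-methoxyphenyl]-4-{[(tert-butyldiphenylsilyl)oxy]methyl}oxolan-2-one | O=C1O[C@@H](c2ccc(OCc3ccccc3)c(OC)c2)[C@@H](C1)CO[Si](c1ccccc1)(c1ccccc1)C(C)(C)C | intermediate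
10 | (4S,5R)-5-[4-(benzyloxy)-3-methoxyphenyl]-4-{[(tert-butyldiphenylsilyl)oxy]methyl}-3-[(dimethylamino)methyl]oxolan-2-one (Mannich base, C-3 epimers, not isolated) | CN(C)CC1C(=O)O[C@@H](c2ccc(OCc3ccccc3)c(OC)c2)[C@@H]1CO[Si](c1ccccc1)(c1ccccc1)C(C)(C)C | intermediate
11 | {[(4S,5R)-5-[4-(benzyloxy)-3-methoxyphenyl]-4-{[(tert-butyldiphenylsilyl)oxy]methyl}-2-oxooxolan-3-yl]methyl}trimethylammonium iodide (not isolated) | C[N+](C)(C)CC1C(=O)O[C@@H](c2ccc(OCc3ccccc3)c(OC)c2)[C@@H]1CO[Si](c1ccccc1)(c1ccccc1)C(C)(C)C.[I-] | intermediate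
12 | (4S,5R)-5-[4-(benzyloxy)-3-methoxyphenyl]-4-{[(tert-butyldiphenylsilyl)oxy]methyl}-3-methylideneoxolan-2-one | C=C1C(=O)O[C@@H](c2ccc(OCc3ccccc3)c(OC)c2)[C@@H]1CO[Si](c1ccccc1)(c1ccccc1)C(C)(C)C | intermediate
13 | 1-(benzyloxy)-4-bromo-2-methoxybenzene | COc1cc(Br)ccc1OCc1ccccc1 | starting material
14 | [4-(benzyloxy)-3-methoxyphenyl]magnesium bromide (not isolated) | COc1cc([Mg]Br)ccc1OCc1ccccc1 | intermediate
15 | bromomagnesium enolate of (4S,5R)-3-{[4-(benzyloxy)-3-methoxyphenyl]methyl}-5-[4-(benzyloxy)-3-methoxyphenyl]-4-{[(tert-butyldiphenylsilyl)oxy]methyl}oxolan-2-one (not isolated) | COc1cc(CC2=C(O[Mg]Br)O[C@@H](c3ccc(OCc4ccccc4)c(OC)c3)[C@@H]2CO[Si](c2ccccc2)(c2ccccc2)C(C)(C)C)ccc1OCc1ccccc1 | intermediate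
16 | (3R,4S,5R)-3-{[4-(benzyloxy)-3-methoxyphenyl]methyl}-5-[4-(benzyloxy)-3-methoxyphenyl]-4-{[(tert-butyldiphenylsilyl)oxy]methyl}-3-hydroxyoxolan-2-one | COc1cc(C[C@]2(O)C(=O)O[C@@H](c3ccc(OCc4ccccc4)c(OC)c3)[C@@H]2CO[Si](c2ccccc2)(c2ccccc2)C(C)(C)C)ccc1OCc1ccccc1 | intermediate
17 | (3R,4S,5R)-3-{[4-(benzyloxy)-3-methoxyphenyl]methyl}-5-[4-(benzyloxy)-3-methoxyphenyl]-4-{[(tert-butyldiphenylsilyl)oxy]methyl}oxolane-2,3-diol (C-2 anomers) | COc1cc(C[C@]2(O)C(O)O[C@@H](c3ccc(OCc4ccccc4)c(OC)c3)[C@@H]2CO[Si](c2ccccc2)(c2ccccc2)C(C)(C)C)ccc1OCc1ccccc1 | intermediate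
18 | (3R,4S,5R)-3-{[4-(benzyloxy)-3-methoxyphenyl]methyl}-5-[4-(benzyloxy)-3-methoxyphenyl]-4-{[(tert-butyldiphenylsilyl)oxy]methyl}oxolan-3-ol | COc1cc(C[C@]2(O)CO[C@@H](c3ccc(OCc4ccccc4)c(OC)c3)[C@@H]2CO[Si](c2ccccc2)(c2ccccc2)C(C)(C)C)ccc1OCc1ccccc1 | intermediate
19 | (3R,4S,5R)-3-{[4-(benzyloxy)-3-methoxyphenyl]methyl}-5-[4-(benzyloxy)-3-methoxyphenyl]-4-(hydroxymethyl)oxolan-3-ol | COc1cc(C[C@]2(O)CO[C@@H](c3ccc(OCc4ccccc4)c(OC)c3)[C@@H]2CO)ccc1OCc1ccccc1 | intermediate
20 | (3R,4S,5R)-5-(4-hydroxy-3-methoxyphenyl)-3-[(4-hydroxy-3-methoxyphenyl)methyl]-4-(hydroxymethyl)oxolan-3-ol | COc1cc(C[C@]2(O)CO[C@@H](c3ccc(O)c(OC)c3)[C@@H]2CO)ccc1O | target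

Total step count: 11. Longest linear sequence: 11 steps (1 and 2 to 20); bromide 13 enters as a commercial compound in step 7.

Steps most likely to fail

Step 7. What may go wrong: 1,2-addition to the lactone carbonyl or enolate-initiated oligomerisation of the methylene lactone competes with the conjugate addition, oxygen transfer to the magnesium enolate is slow, or oxygen is delivered to the wrong face. Fallback: the two events are separated. From 12, a Rh-catalysed 1,4-addition of [4-(benzyloxy)-3-methoxyphenyl]boronic acid ([RhCl(cod)]2, KOH, dioxane/H2O, 50 °C) forms the same aryl–CH2 bond and, after protonation, should give the α-benzyl lactone F1. Its potassium enolate (KN(SiMe3)2, THF, −78 °C) is then hydroxylated with the same oxaziridine anti to the silyloxymethyl group, which comes back to the route at 16.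

Step 9. What may go wrong: BF3·OEt2 ionises the benzylic C-5–O bond of the electron-rich aryl oxolane besides the lactol, which leads to over-reduction, Friedel–Crafts closure onto the second arene or loss of the ring. Fallback: the ring is opened on purpose and closed again from the benzylic side. From 17, NaBH4 (MeOH, 0 °C) should reduce the lactol to the triol F2. A catalytic Brønsted acid (PPTS or camphorsulfonic acid, CH2Cl2, 0 °C) then generates the benzylic cation, which the primary hydroxyl captures in a 5-exo closure to the thermodynamically preferred 4,5-trans oxolane, coming back to the route at 18.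

Step 11. What may go wrong: hydrogenolysis does not stop at the two aryl benzyl ethers and also cleaves the benzylic C-5–O bond of the ring. Fallback: the benzyl ethers are removed before the ring exists. From 17, the triol F2 (NaBH4, as above) is desilylated (n-Bu4NF, THF) to the tetraol F3. Hydrogenolysis of this acyclic compound (H2, Pd/C, EtOAc), whose benzylic hydroxyl is much less prone to cleavage than a benzylic ether, should give the bisphenol F4. Gentle acid (PPTS, MeCN, rt) then closes the oxolane through the para-quinone methide with the 4,5-trans preference, coming back to the route at 20.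

Further compounds
F1 | step 7 | (4S,5R)-3-{[4-(benzyloxy)-3-methoxyphenyl]methyl}-5-[4-(benzyloxy)-3-methoxyphenyl]-4-{[(tert-butyldiphenylsilyl)oxy]methyl}oxolan-2-one (C-3 epimers) | COc1cc(CC2C(=O)O[C@@H](c3ccc(OCc4ccccc4)c(OC)c3)[C@@H]2CO[Si](c2ccccc2)(c2ccccc2)C(C)(C)C)ccc1OCc1ccccc1
F2 | step 9 | (1R,2S,3R)-1-[4-(benzyloxy)-3-methoxyphenyl]-3-{[4-(benzyloxy)-3-methoxyphenyl]methyl}-2-{[(tert-butyldiphenylsilyl)oxy]methyl}butane-1,3,4-triol | COc1cc(C[C@](O)(CO)[C@@H](CO[Si](c2ccccc2)(c2ccccc2)C(C)(C)C)[C@@H](O)c2ccc(OCc3ccccc3)c(OC)c2)ccc1OCc1ccccc1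
F3 | step 11 | (1R,2S,3R)-1-[4-(benzyloxy)-3-methoxyphenyl]-3-{[4-(benzyloxy)-3-methoxyphenyl]methyl}-2-(hydroxymethyl)butane-1,3,4-triol | COc1cc(C[C@](O)(CO)[C@@H](CO)[C@@H](O)c2ccc(OCc3ccccc3)c(OC)c2)ccc1OCc1ccccc1
F4 | step 11 | (1R,2S,3R)-1-(4-hydroxy-3-methoxyphenyl)-3-[(4-hydroxy-3-methoxyphenyl)methyl]-2-(hydroxymethyl)butane-1,3,4-triol | COc1cc(C[C@](O)(CO)[C@@H](CO)[C@@H](O)c2ccc(O)c(OC)c2)ccc1O
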